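**Even feed.** A steady pump adds the free monomer evenly, so by 80.0 s the autumn run has received 53.3% of its charge, and dosing ends at 2.5 min.

| flask | free monomer | initiator | remark | time |
|---|---|---|---|---|
| summer | 0.079 mM (fed, over 2.5 min) | 4 µM | run made earlier; the fed solution adds 0.20 times the starting volume |  |
| dusk | 0.13 mM (fed, over 2.5 min) | 4 µM | run made earlier; the fed solution adds 0.20 times the starting volume |  |
| autumn | 0.18 mM (fed, over 2.5 min) | 4 µM | run made earlier; the fed solution adds 0.20 times the starting volume |  |
| west | 0.20 mM (fed, over 2.5 min) | 4.0 µM | the fed solution adds 0.20 times the starting volume | 2.5 min |
| north | 0.10 mM (fed, over 2.5 min) | 4.0 µM | the fed solution adds 0.20 times the starting volume | 2.5 min |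

- summer (time / s: monomer in chains / %, free monomer / %): 10.0: 1, 6; 12.0: 0, 7; 20.0: 0, 13; 40.0: 4, 25; 80.0: 20, 35
- dusk (time / s: monomer in chains / %, free monomer / %): 10.0: 0, 6; 20.0: 0, 13; 40.0: 3, 25; 50.0: 7, 26; 80.0: 26, 29
- autumn (time / s: monomer in chains / %, free monomer / %): 15.0: 0, 10; 30.0: 3, 20; 50.0: 7, 25; 60.0: 13, 29; 80.0: 28, 28

(each reading ± 1.5 percentage points)

- charges are per starting volume, the dose included; the dosed solution carries all of it
- the average divides the monomer in chains by the number of chains begun, living and dead together
- the earlier runs do not show the number of chains; that part of a forecast is a guess
- percentages count the whole charge, also what has not yet gone in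

- which of the two ends with the longer chains by the average number of monomer units in a chain (chains begun, living or dead) ("neither" if they lie within 10%) (west / north / neither)
- average number of monomer units in a chain (chains begun, living or dead) at the end, west
- average number of monomer units in a chain (chains begun, living or dead) at the end, north

**Odd pair.** At 80.0 s the autumn run holds 28% of its charge as free monomer and the dusk run 29%, although autumn was charged 1.38 times as much and both feeds are still running.

**Level cleared.** Free monomer gains the feed and loses a pseudo-first-order term: a constant, which grows with the number of growing chains, times its own amount. Integrated at a fixed constant, this gives a share that climbs and levels off at feed over constant. Autumn's reading puts the time scale at 42.0 s, and dosing lasts longer than that. Counted in percent of the charge, the charge cancels from that level, which leaves the number of chains. Dusk and autumn both received 4 µM of initiator, and their like readings suggest a like number of chains at that time. The summer run, with the same initiator, reads 35% of free monomer then, so this suggestion rests on dusk and autumn.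

**Floor length.** If the levels hold to the end, autumn's reading leaves 72.0% of west's charge in chains, and dusk's reading leaves 71.0% of north's. Converted monomer over initiator charged is then 36.0 for west and 17.8 for north. This floor length, conversion times the charge ratio, is the average if each initiator begins one chain, and a lower bound if some begin none. On the assumption that each initiator begins one chain, this reckoning commits to about those lengths, with west longer by a factor of 2.03.

**The forecast.** It says west, with 75 and 37, on the ground “I guess about half the initiator has started”, so it shares the winner with this reckoning and differs on the lengths.

**The flask.** West ends at 41.3 units per chain and north at 21.9, so west has the longer chains.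

    free monomer + initiator → living end + monomer in chains (k = 526 /M/s)
    free monomer + living end → monomer in chains + living end, rate k2*[living end]*[free monomer] (k = 9430 /M/s)
    initiator + monomer in chains → spent initiator (k = 40.9 /M/s)

**Floor tested.** West ends with 76.5% of its charge in chains and 3.4% of its initiator unbound, and on that conversion the floor length is 38.3. A neighbour of west charged with 0.80 mM of free monomer ends with 79.1% in chains and 0% of its initiator unbound. Its floor length is 158, and its average is 161.

All runs are calculated for substances that don't exist, noise included.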